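## Retrosynthetic overview

1. The target is an ester between C12 of half A and the C13′ oxygen of half B, and the two halves are antipodes. It is cut at this ester (Yamaguchi) into two mirror-image bicyclic lactones, one freed at C12 and the other at its C4′/C13′ diol.
2. The strategy rests on the seven-membered lactone ring of each half (C5–C11(=O)–O10–C9–C8=C7–C6), trans-fused to the cyclohexane C1–C6. A C11 carboxyl and a C7 formyl carbon sit on the adjacent trans carbons C5 and C6 and are bridged by C9–C8(–C12), the carbon skeleton of a 2-phosphonoacrylate, so O10–C9 and C7=C8 are disconnected together.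
3. The trans aldehyde acid (C4/C13 diol as acetonide) comes from a cryptone antipode by vinyl cuprate addition (C7), enolate alkylation with BnOCH2Cl (C11), axial sulfonium ylide epoxidation and hydroxide opening (C13, C4–O), then oxidation-level adjustment.
4. Both cryptone antipodes come from 4-isopropylcyclohexanone by enantioselective deprotonation with either antipode of a chiral lithium amide, followed by Saegusa–Ito oxidation.
5. Ring order: cyclohexane (present from the start), protecting dioxolane, oxepinone ring last in each half (step 12, repeated on the antipode in step 24), then union of the halves and two deprotections.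

Key step: step 12

## Numbering, assumption and remark

- Atom numbering in each half: C1 (CH bearing isopropyl), C2, C3, C4 (carbinol), C5 and C6 (ring fusion), C7=C8 (enoate), C9 (lactone OCH2), O10, C11 (lactone C=O), C12 (carboxyl on C8), C13 (CH2O on C4). Primed numbers refer to half B.
- Half A (free diol, C12 esterified) has the configuration derived from (R)-cryptone (R series). Half B (C13′ esterified, free C12′ acid) is its mirror image, derived from (S)-cryptone (S series).
- Assumption: lithium (R,R)-bis(1-phenylethyl)amide is taken to give the (S)-enol silane, the sense known for 4-substituted cyclohexanones. If the sense were opposite, the two amide antipodes would change places between steps 2 and 14.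
- Remark: because the halves are antipodes made separately, residual minor enantiomer of either series should end up mainly in diastereomeric dimers at the union, removable by chromatography of the coupled ester.
- The C11 oxygen is carried as a benzyl ether, because BnOCH2Cl is a stock reagent and the benzyl group can be removed reductively without touching the vinyl group.

## Route

### Reagent

Step 1
Reactants: 1 allyl diethylphosphonoacetate
Product: 3 allyl 2-(diethoxyphosphoryl)acrylate, via allyloxy adduct 2 (not isolated)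
Conditions: (CH2O)n, piperidine (cat.), allyl alcohol, 80 °C; then TsOH·H2O (cat.), toluene, reflux (Dean–Stark)
Reagents that add atoms: paraformaldehyde, C=O
Why: Knoevenagel-type hydroxymethylation of the active methylene compound, in which the alcohol solvent traps the reactive acrylate as its β-alkoxy adduct 2 (allyl alcohol is chosen so that transesterification cannot change the ester) and acid-catalysed β-elimination with removal of allyl alcohol then releases 3, to be used freshly distilled.

### R series (half A)

Step 2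
Reactants: 4 4-isopropylcyclohexanone
Product: 6 trimethyl{[(4S)-4-(propan-2-yl)cyclohex-1-en-1-yl]oxy}silane, via lithium enolate 5 (not isolated)
Conditions: (R,R)-bis(1-phenylethyl)amine, n-BuLi, THF, −78 °C; then TMSCl and 4, −100 °C (in situ quench)
Reagents that add atoms: chlorotrimethylsilane, C[Si](C)(C)Cl
Why: Enantioselective deprotonation of the prochiral ketone by a C2-symmetric chiral lithium amide (Koga–Simpkins desymmetrisation) with in situ silylation, which distinguishes the enantiotopic α-methylene groups and so fixes the configuration of the isopropyl-bearing carbon (C1 of the target).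

Step 3
Reactants: 6 trimethyl{[(4S)-4-(propan-2-yl)cyclohex-1-en-1-yl]oxy}silane
Product: 7 (R)-cryptone
Conditions: Pd(OAc)2 (10 mol %), O2 (1 atm), DMSO, rt
Reagents that add atoms: none
Why: Saegusa–Ito oxidation, in which the enol silane transmetalates to a divalent palladium enolate, β-hydride elimination places the alkene regiospecifically on the silylated side, O2 reoxidises zerovalent palladium and the stereocentre is not involved.

Step 4
Reactants: 7 (R)-cryptone; 8 vinylmagnesium bromide
Product: 9 trimethyl{[(3R,4R)-3-ethenyl-4-(propan-2-yl)cyclohex-1-en-1-yl]oxy}silane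
Conditions: CuBr·SMe2 (10 mol %), TMSCl, DMPU, THF, −78 °C; Et3N quench
Reagents that add atoms: chlorotrimethylsilane, C[Si](C)(C)Cl
Why: Copper-catalysed conjugate addition of the Grignard reagent accelerated by TMSCl, in which the vinyl group enters C6 anti to the adjacent isopropyl group (trans product) and the enolate is trapped regiospecifically as its silyl ether.

Step 5
Reactants: 9 trimethyl{[(3R,4R)-3-ethenyl-4-(propan-2-yl)cyclohex-1-en-1-yl]oxy}silane
Product: 11 (2R,3R,4R)-2-[(benzyloxy)methyl]-3-ethenyl-4-(propan-2-yl)cyclohexan-1-one, via lithium enolate 10 (not isolated)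
Conditions: MeLi, THF, 0 °C; then BnOCH2Cl, −78 → −20 °C
Reagents that add atoms: benzyl chloromethyl ether, ClCOCc1ccccc1
Why: Regiospecific lithium enolate generation from the enol silane followed by C-alkylation with the reactive chloromethyl ether in THF without polar additive, the electrophile approaching C5 anti to the neighbouring vinyl group to give the all-equatorial 2,3-trans ketone, which is also the thermodynamic epimer.

Step 6
Reactants: 11 (2R,3R,4R)-2-[(benzyloxy)methyl]-3-ethenyl-4-(propan-2-yl)cyclohexan-1-one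
Product: 12 (3S,4R,5R,6R)-4-[(benzyloxy)methyl]-5-ethenyl-6-(propan-2-yl)-1-oxaspiro[2.5]octane
Conditions: Me3S+ I−, n-BuLi, THF, −10 °C; then 11, −10 → 0 °C
Reagents that add atoms: trimethylsulfonium iodide, C[S+](C)C.[I-]
Why: Corey–Chaykovsky epoxidation, in which the unstabilised sulfonium ylide adds irreversibly along the axial trajectory of the chair ketone (the equatorial benzyloxymethyl group further disfavours equatorial attack), so that the new C4–C13 bond is axial and the oxygen equatorial, the C4 configuration of the target.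

Step 7
Reactants: 12 (3S,4R,5R,6R)-4-[(benzyloxy)methyl]-5-ethenyl-6-(propan-2-yl)-1-oxaspiro[2.5]octane
Product: 13 (1S,2R,3R,4R)-2-[(benzyloxy)methyl]-3-ethenyl-1-(hydroxymethyl)-4-(propan-2-yl)cyclohexan-1-ol
Conditions: KOH, DMSO/H2O (4:1), 100 °C
Reagents that add atoms: water (delivered as hydroxide), O
Why: Base-mediated epoxide hydrolysis, in which hydroxide opens the oxirane by SN2 attack at the unsubstituted CH2 carbon (C13) so that the C4–O bond and its configuration stay untouched (acid would ionise the tertiary carbon), while the benzyl ether and vinyl group are inert.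

Step 8
Reactants: 13 (1S,2R,3R,4R)-2-[(benzyloxy)methyl]-3-ethenyl-1-(hydroxymethyl)-4-(propan-2-yl)cyclohexan-1-ol
Product: 14 (5S,6R,7R,8R)-6-[(benzyloxy)methyl]-7-ethenyl-2,2-dimethyl-8-(propan-2-yl)-1,3-dioxaspiro[4.5]decane
Conditions: Me2C(OMe)2, PPTS (cat.), CH2Cl2, rt
Reagents that add atoms: 2,2-dimethoxypropane, COC(C)(C)OC
Why: Acid-catalysed transacetalisation closes the five-membered isopropylidene acetal over the 1,2-diol and masks both hydroxyls for the oxidation and annulation steps.

Step 9
Reactants: 14 (5S,6R,7R,8R)-6-[(benzyloxy)methyl]-7-ethenyl-2,2-dimethyl-8-(propan-2-yl)-1,3-dioxaspiro[4.5]decane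
Product: 15 [(5S,6R,7R,8R)-7-ethenyl-2,2-dimethyl-8-(propan-2-yl)-1,3-dioxaspiro[4.5]decan-6-yl]methanol
Conditions: lithium 4,4′-di-tert-butylbiphenylide (LiDBB), THF, −78 °C; NH4Cl (aq)
Reagents that add atoms: none
Why: Reductive cleavage of the benzyl ether by single-electron transfer from the arene radical anion at low temperature, which leaves the isolated vinyl group and the acetonide intact where hydrogenolysis would saturate the alkene.

Step 10
Reactants: 15 [(5S,6R,7R,8R)-7-ethenyl-2,2-dimethyl-8-(propan-2-yl)-1,3-dioxaspiro[4.5]decan-6-yl]methanol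
Product: 17 (5S,6S,7R,8R)-7-ethenyl-2,2-dimethyl-8-(propan-2-yl)-1,3-dioxaspiro[4.5]decane-6-carboxylic acid, via aldehyde 16 (not isolated)
Conditions: TEMPO (cat.), PhI(OAc)2, MeCN/pH 7 phosphate buffer (1:1), rt
Reagents that add atoms: water, O
Why: Oxoammonium (TEMPO) oxidation of the primary alcohol to aldehyde 16 and, through its hydrate, on to the carboxylic acid, the neutral buffer protecting the acetonide and the equatorial C5 substituent having no driving force to epimerise.

Step 11
Reactants: 17 (5S,6S,7R,8R)-7-ethenyl-2,2-dimethyl-8-(propan-2-yl)-1,3-dioxaspiro[4.5]decane-6-carboxylic acid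
Product: 19 (5S,6S,7R,8R)-7-formyl-2,2-dimethyl-8-(propan-2-yl)-1,3-dioxaspiro[4.5]decane-6-carboxylic acid, via ozonide 18 (not isolated)
Conditions: O3, CH2Cl2, −78 °C; then PPh3, −78 °C → rt
Reagents that add atoms: ozone, [O-][O+]=O
Why: Ozonolysis of the terminal alkene with reductive work-up cleaves the vinyl group to the C7 aldehyde without touching C6 and gives the trans γ-oxo acid, which is used directly.

Step 12
Reactants: 19 (5S,6S,7R,8R)-7-formyl-2,2-dimethyl-8-(propan-2-yl)-1,3-dioxaspiro[4.5]decane-6-carboxylic acid; 3 allyl 2-(diethoxyphosphoryl)acrylate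
Product: 22 allyl ester acetonide of the half A lactone (trans-fused oxepinone; 5aS,6R,9S,9aS in 2-benzoxepine numbering), via cesium carboxylate 20 (not isolated), via C8 carbanion 21 (not isolated)
Conditions: Cs2CO3, 3 (slow addition), MeCN, high dilution, 0 °C → rt
Reagents that add atoms: none
Why: Proposed new method: Cs2CO3 converts 19 into cesium carboxylate 20, which adds reversibly through O10 to the β-carbon (C9) of the doubly activated acrylate 3 to give the phosphonate-stabilised C8 carbanion 21, and this is drained irreversibly by intramolecular Horner–Wadsworth–Emmons olefination of the neighbouring C7 aldehyde (7-exo-trig addition, then loss of diethyl phosphate). The closest known reaction type is the tandem oxa-Michael/Horner–Wadsworth–Emmons annulation of hydroxy aldehydes with 2-phosphonoacrylates, extended here from an alkoxide to a carboxylate donor. The oxepinone ring closes in the olefination event, so its C7=C8 alkene is necessarily cis within the ring, and a five-membered lactone is excluded because oxygen can bond only to C9. No stereocentre is created, C5 and C6 are carried through, and their trans relationship is the thermodynamic one should C6 enolise. The step needs the carboxylate to add to 3 faster than the aldehyde enolate forms and reacts at carbon, which the mild carbonate base, the full ionisation of the acid (keeping the γ-oxo acid in its open form) and the gauche, trans-diequatorial placement of carboxylate and formyl groups on C5 and C6 should secure.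

Step 13
Reactants: 22 allyl ester acetonide of the half A lactone
Product: 23 half A lactone acid with acetonide (free C12 carboxylic acid)
Conditions: Pd(PPh3)4 (cat.), PhNHMe, THF, 0 °C
Reagents that add atoms: none
Why: Tsuji–Trost deallylation, in which zerovalent palladium should ionise the unhindered allyl ester much faster than the trisubstituted, ring-bound allylic C9–O10 bond of the lactone, and the weakly basic N-methylaniline traps the allyl fragment without attacking lactone, enoate or acetonide.

### S series (half B)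

Step 14
Reactants: 4 4-isopropylcyclohexanone
Product: 25 trimethyl{[(4R)-4-(propan-2-yl)cyclohex-1-en-1-yl]oxy}silane, via lithium enolate 24 (not isolated)
Conditions: (S,S)-bis(1-phenylethyl)amine, n-BuLi, THF, −78 °C; then TMSCl and 4, −100 °C (in situ quench)
Reagents that add atoms: chlorotrimethylsilane, C[Si](C)(C)Cl
Why: Mirror image of step 2, the antipodal chiral lithium amide removing the other enantiotopic α-hydrogen in the same enantioselective deprotonation and so setting C1′.

Step 15
Reactants: 25 trimethyl{[(4R)-4-(propan-2-yl)cyclohex-1-en-1-yl]oxy}silane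
Product: 26 (S)-cryptone
Conditions: Pd(OAc)2 (10 mol %), O2 (1 atm), DMSO, rt
Reagents that add atoms: none
Why: Mirror image of step 3, a Saegusa–Ito oxidation through a divalent palladium enolate that does not involve the stereocentre.

Step 16
Reactants: 26 (S)-cryptone; 8 vinylmagnesium bromide
Product: 27 trimethyl{[(3S,4S)-3-ethenyl-4-(propan-2-yl)cyclohex-1-en-1-yl]oxy}silane
Conditions: CuBr·SMe2 (10 mol %), TMSCl, DMPU, THF, −78 °C; Et3N quench
Reagents that add atoms: chlorotrimethylsilane, C[Si](C)(C)Cl
Why: Mirror image of step 4, a copper-catalysed conjugate addition with silyl trapping in which the vinyl group enters anti to the isopropyl group.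

Step 17
Reactants: 27 trimethyl{[(3S,4S)-3-ethenyl-4-(propan-2-yl)cyclohex-1-en-1-yl]oxy}silane
Product: 29 (2S,3S,4S)-2-[(benzyloxy)methyl]-3-ethenyl-4-(propan-2-yl)cyclohexan-1-one, via lithium enolate 28 (not isolated)
Conditions: MeLi, THF, 0 °C; then BnOCH2Cl, −78 → −20 °C
Reagents that add atoms: benzyl chloromethyl ether, ClCOCc1ccccc1
Why: Mirror image of step 5, a regiospecific enolate C-alkylation anti to the vinyl group that gives the all-equatorial ketone.

Step 18
Reactants: 29 (2S,3S,4S)-2-[(benzyloxy)methyl]-3-ethenyl-4-(propan-2-yl)cyclohexan-1-one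
Product: 30 (3R,4S,5S,6S)-4-[(benzyloxy)methyl]-5-ethenyl-6-(propan-2-yl)-1-oxaspiro[2.5]octane
Conditions: Me3S+ I−, n-BuLi, THF, −10 °C; then 29, −10 → 0 °C
Reagents that add atoms: trimethylsulfonium iodide, C[S+](C)C.[I-]
Why: Mirror image of step 6, a Corey–Chaykovsky epoxidation by axial attack of the sulfonium ylide that sets C4′ with axial C13′ and equatorial oxygen.

Step 19
Reactants: 30 (3R,4S,5S,6S)-4-[(benzyloxy)methyl]-5-ethenyl-6-(propan-2-yl)-1-oxaspiro[2.5]octane
Product: 31 (1R,2S,3S,4S)-2-[(benzyloxy)methyl]-3-ethenyl-1-(hydroxymethyl)-4-(propan-2-yl)cyclohexan-1-ol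
Conditions: KOH, DMSO/H2O (4:1), 100 °C
Reagents that add atoms: water (delivered as hydroxide), O
Why: Mirror image of step 7, an SN2 opening of the epoxide by hydroxide at the CH2 carbon that retains the C4′ configuration.

Step 20
Reactants: 31 (1R,2S,3S,4S)-2-[(benzyloxy)methyl]-3-ethenyl-1-(hydroxymethyl)-4-(propan-2-yl)cyclohexan-1-ol
Product: 32 (5R,6S,7S,8S)-6-[(benzyloxy)methyl]-7-ethenyl-2,2-dimethyl-8-(propan-2-yl)-1,3-dioxaspiro[4.5]decane
Conditions: Me2C(OMe)2, PPTS (cat.), CH2Cl2, rt
Reagents that add atoms: 2,2-dimethoxypropane, COC(C)(C)OC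
Why: Mirror image of step 8, an acid-catalysed transacetalisation to the isopropylidene acetal of the 1,2-diol.

Step 21
Reactants: 32 (5R,6S,7S,8S)-6-[(benzyloxy)methyl]-7-ethenyl-2,2-dimethyl-8-(propan-2-yl)-1,3-dioxaspiro[4.5]decane
Product: 33 [(5R,6S,7S,8S)-7-ethenyl-2,2-dimethyl-8-(propan-2-yl)-1,3-dioxaspiro[4.5]decan-6-yl]methanol
Conditions: lithium 4,4′-di-tert-butylbiphenylide (LiDBB), THF, −78 °C; NH4Cl (aq)
Reagents that add atoms: none
Why: Mirror image of step 9, a reductive benzyl ether cleavage by electron transfer that spares the vinyl group and the acetonide.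

Step 22
Reactants: 33 [(5R,6S,7S,8S)-7-ethenyl-2,2-dimethyl-8-(propan-2-yl)-1,3-dioxaspiro[4.5]decan-6-yl]methanol
Product: 35 (5R,6R,7S,8S)-7-ethenyl-2,2-dimethyl-8-(propan-2-yl)-1,3-dioxaspiro[4.5]decane-6-carboxylic acid, via aldehyde 34 (not isolated)
Conditions: TEMPO (cat.), PhI(OAc)2, MeCN/pH 7 phosphate buffer (1:1), rt
Reagents that add atoms: water, O
Why: Mirror image of step 10, a TEMPO (oxoammonium) oxidation of the primary alcohol through aldehyde 34 to the acid under neutral buffering.

Step 23
Reactants: 35 (5R,6R,7S,8S)-7-ethenyl-2,2-dimethyl-8-(propan-2-yl)-1,3-dioxaspiro[4.5]decane-6-carboxylic acid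
Product: 37 (5R,6R,7S,8S)-7-formyl-2,2-dimethyl-8-(propan-2-yl)-1,3-dioxaspiro[4.5]decane-6-carboxylic acid, via ozonide 36 (not isolated)
Conditions: O3, CH2Cl2, −78 °C; then PPh3, −78 °C → rt
Reagents that add atoms: ozone, [O-][O+]=O
Why: Mirror image of step 11, an ozonolysis of the vinyl group with reductive work-up that gives the trans γ-oxo acid.

Step 24
Reactants: 37 (5R,6R,7S,8S)-7-formyl-2,2-dimethyl-8-(propan-2-yl)-1,3-dioxaspiro[4.5]decane-6-carboxylic acid; 3 allyl 2-(diethoxyphosphoryl)acrylate
Product: 40 allyl ester acetonide of the half B lactone (trans-fused oxepinone; 5aR,6S,9R,9aR in 2-benzoxepine numbering), via cesium carboxylate 38 (not isolated), via C8 carbanion 39 (not isolated)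
Conditions: Cs2CO3, 3 (slow addition), MeCN, high dilution, 0 °C → rt
Reagents that add atoms: none
Why: Proposed new method: as in step 12 on the antipode, cesium carboxylate 38 adds reversibly through O10′ to C9′ of acrylate 3 and the resulting phosphonate carbanion 39 is consumed irreversibly by intramolecular Horner–Wadsworth–Emmons olefination of the C7′ aldehyde (7-exo-trig addition, then loss of diethyl phosphate). The closest known reaction type is the tandem oxa-Michael/Horner–Wadsworth–Emmons annulation of hydroxy aldehydes with 2-phosphonoacrylates. The seven-membered lactone closes by olefination with its alkene cis in the ring, and no stereocentre is formed. The required preference for carboxylate addition over reaction of the aldehyde enolate rests on the mild base, the ionised acid and the gauche trans-diequatorial arrangement at C5′ and C6′.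

Step 25
Reactants: 40 allyl ester acetonide of the half B lactone
Product: 41 half B lactone diol allyl ester (free C4′ and C13′ hydroxyls)
Conditions: AcOH/H2O/THF (3:1:1), 40 °C
Reagents that add atoms: none
Why: Acid-catalysed acetal hydrolysis, the spiro-dioxolane being the most acid-labile group while allyl ester and lactone survive dilute acetic acid, and the mild medium is chosen so that the freed C13′ hydroxyl does not transacylate the neighbouring lactone.

### Union and end game

Step 26
Reactants: 23 half A lactone acid with acetonide; 41 half B lactone diol allyl ester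
Product: 43 coupled ester (C12–O–C13′) carrying the half A acetonide and the half B allyl ester, via mixed anhydride 42 (not isolated)
Conditions: 2,4,6-Cl3C6H2COCl, Et3N, toluene, rt; then 41, DMAP (cat.), rt
Reagents that add atoms: none
Why: Yamaguchi esterification, in which mixed anhydride 42 acylates the primary C13′ hydroxyl of 41 under DMAP catalysis while the tertiary C4′ hydroxyl is too hindered to compete, and no stereocentre is involved.

Step 27
Reactants: 43 coupled ester carrying the half A acetonide and the half B allyl ester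
Product: 44 coupled ester with free C12′ carboxylic acid and half A acetonide
Conditions: Pd(PPh3)4 (cat.), PhNHMe, THF, 0 °C
Reagents that add atoms: none
Why: Tsuji–Trost deallylation as in step 13, zerovalent palladium ionising the simple allyl ester in preference to the two hindered allylic lactone C–O bonds, with N-methylaniline as a mild allyl acceptor.

Step 28
Reactants: 44 coupled ester with free C12′ carboxylic acid and half A acetonide
Product: 45 CNP0340505.1
Conditions: AcOH/H2O/THF (3:1:1), rt → 40 °C
Reagents that add atoms: none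
Why: Mild acid-catalysed hydrolysis of the isopropylidene acetal frees the C4/C13 diol of half A under conditions that should leave the ester link, both lactones and the tertiary alcohols untouched.

## Compound list

1 | allyl diethylphosphonoacetate | C=CCOC(=O)CP(=O)(OCC)OCC | starting material
2 | allyl 3-(allyloxy)-2-(diethoxyphosphoryl)propanoate | C=CCOCC(C(=O)OCC=C)P(=O)(OCC)OCC | intermediate (not isolated)
3 | allyl 2-(diethoxyphosphoryl)acrylate | C=C(C(=O)OCC=C)P(=O)(OCC)OCC | intermediate
4 | 4-isopropylcyclohexanone | CC(C)C1CCC(=O)CC1 | starting material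
5 | lithium (4S)-4-(propan-2-yl)cyclohex-1-en-1-olate | CC(C)[C@H]1CCC([O-])=CC1.[Li+] | intermediate (not isolated)
6 | trimethyl{[(4S)-4-(propan-2-yl)cyclohex-1-en-1-yl]oxy}silane | CC(C)[C@H]1CCC(O[Si](C)(C)C)=CC1 | intermediate
7 | (R)-cryptone, (4R)-4-(propan-2-yl)cyclohex-2-en-1-one | CC(C)[C@H]1CCC(=O)C=C1 | intermediate
8 | vinylmagnesium bromide | C=C[Mg]Br | starting material
9 | trimethyl{[(3R,4R)-3-ethenyl-4-(propan-2-yl)cyclohex-1-en-1-yl]oxy}silane (vinyl trans to isopropyl) | CC(C)[C@H]1CCC(O[Si](C)(C)C)=C[C@@H]1C=C | intermediate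
10 | lithium (3R,4R)-3-ethenyl-4-(propan-2-yl)cyclohex-1-en-1-olate | CC(C)[C@H]1CCC([O-])=C[C@@H]1C=C.[Li+] | intermediate (not isolated)
11 | (2R,3R,4R)-2-[(benzyloxy)methyl]-3-ethenyl-4-(propan-2-yl)cyclohexan-1-one (all substituents equatorial) | CC(C)[C@H]1CCC(=O)[C@@H](COCc2ccccc2)[C@@H]1C=C | intermediate
12 | (3S,4R,5R,6R)-4-[(benzyloxy)methyl]-5-ethenyl-6-(propan-2-yl)-1-oxaspiro[2.5]octane (epoxide CH2 axial, O equatorial) | CC(C)[C@H]1CC[C@@]2(CO2)[C@@H](COCc3ccccc3)[C@@H]1C=C | intermediate
13 | (1S,2R,3R,4R)-2-[(benzyloxy)methyl]-3-ethenyl-1-(hydroxymethyl)-4-(propan-2-yl)cyclohexan-1-ol | CC(C)[C@H]1CC[C@@](O)(CO)[C@@H](COCc2ccccc2)[C@@H]1C=C | intermediate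
14 | (5S,6R,7R,8R)-6-[(benzyloxy)methyl]-7-ethenyl-2,2-dimethyl-8-(propan-2-yl)-1,3-dioxaspiro[4.5]decane | CC(C)[C@H]1CC[C@@]2(COC(C)(C)O2)[C@@H](COCc3ccccc3)[C@@H]1C=C | intermediate
15 | [(5S,6R,7R,8R)-7-ethenyl-2,2-dimethyl-8-(propan-2-yl)-1,3-dioxaspiro[4.5]decan-6-yl]methanol | CC(C)[C@H]1CC[C@@]2(COC(C)(C)O2)[C@@H](CO)[C@@H]1C=C | intermediate
16 | (5S,6S,7R,8R)-7-ethenyl-2,2-dimethyl-8-(propan-2-yl)-1,3-dioxaspiro[4.5]decane-6-carbaldehyde | CC(C)[C@H]1CC[C@@]2(COC(C)(C)O2)[C@@H](C=O)[C@@H]1C=C | intermediate (not isolated)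
17 | (5S,6S,7R,8R)-7-ethenyl-2,2-dimethyl-8-(propan-2-yl)-1,3-dioxaspiro[4.5]decane-6-carboxylic acid | CC(C)[C@H]1CC[C@@]2(COC(C)(C)O2)[C@@H](C(=O)O)[C@@H]1C=C | intermediate
18 | secondary ozonide (1,2,4-trioxolan-3-yl in place of the vinyl group of 17) | CC(C)[C@H]1CC[C@@]2(COC(C)(C)O2)[C@@H](C(=O)O)[C@@H]1C3OCOO3 | intermediate (not isolated)
19 | (5S,6S,7R,8R)-7-formyl-2,2-dimethyl-8-(propan-2-yl)-1,3-dioxaspiro[4.5]decane-6-carboxylic acid (trans aldehyde acid) | CC(C)[C@H]1CC[C@@]2(COC(C)(C)O2)[C@@H](C(=O)O)[C@@H]1C=O | intermediate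
20 | cesium carboxylate of 19 | CC(C)[C@H]1CC[C@@]2(COC(C)(C)O2)[C@@H](C(=O)[O-])[C@@H]1C=O.[Cs+] | intermediate (not isolated)
21 | cesium C8 carbanion: ester of 19 with the 2-(allyloxycarbonyl)-2-(diethoxyphosphoryl)ethyl unit | CC(C)[C@H]1CC[C@@]2(COC(C)(C)O2)[C@@H](C(=O)OC[C-](C(=O)OCC=C)P(=O)(OCC)OCC)[C@@H]1C=O.[Cs+] | intermediate (not isolated)
22 | allyl (5aS,6R,9S,9aS)-9-hydroxy-9-(hydroxymethyl)-1-oxo-6-(propan-2-yl)-1,3,5a,6,7,8,9,9a-octahydro-2-benzoxepine-4-carboxylate, as the isopropylidene acetal of its two hydroxyls | CC(C)[C@H]1CC[C@@]3(COC(C)(C)O3)[C@H]2C(=O)OCC(C(=O)OCC=C)=C[C@H]12 | intermediate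
23 | (5aS,6R,9S,9aS)-9-hydroxy-9-(hydroxymethyl)-1-oxo-6-(propan-2-yl)-1,3,5a,6,7,8,9,9a-octahydro-2-benzoxepine-4-carboxylic acid, as the isopropylidene acetal | CC(C)[C@H]1CC[C@@]3(COC(C)(C)O3)[C@H]2C(=O)OCC(C(=O)O)=C[C@H]12 | intermediate
24 | lithium (4R)-4-(propan-2-yl)cyclohex-1-en-1-olate | CC(C)[C@@H]1CCC([O-])=CC1.[Li+] | intermediate (not isolated)
25 | trimethyl{[(4R)-4-(propan-2-yl)cyclohex-1-en-1-yl]oxy}silane | CC(C)[C@@H]1CCC(O[Si](C)(C)C)=CC1 | intermediate
26 | (S)-cryptone, (4S)-4-(propan-2-yl)cyclohex-2-en-1-one | CC(C)[C@@H]1CCC(=O)C=C1 | intermediate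
27 | trimethyl{[(3S,4S)-3-ethenyl-4-(propan-2-yl)cyclohex-1-en-1-yl]oxy}silane | CC(C)[C@@H]1CCC(O[Si](C)(C)C)=C[C@H]1C=C | intermediate
28 | lithium (3S,4S)-3-ethenyl-4-(propan-2-yl)cyclohex-1-en-1-olate | CC(C)[C@@H]1CCC([O-])=C[C@H]1C=C.[Li+] | intermediate (not isolated)
29 | (2S,3S,4S)-2-[(benzyloxy)methyl]-3-ethenyl-4-(propan-2-yl)cyclohexan-1-one | CC(C)[C@@H]1CCC(=O)[C@H](COCc2ccccc2)[C@H]1C=C | intermediate
30 | (3R,4S,5S,6S)-4-[(benzyloxy)methyl]-5-ethenyl-6-(propan-2-yl)-1-oxaspiro[2.5]octane | CC(C)[C@@H]1CC[C@]2(CO2)[C@H](COCc3ccccc3)[C@H]1C=C | intermediate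
31 | (1R,2S,3S,4S)-2-[(benzyloxy)methyl]-3-ethenyl-1-(hydroxymethyl)-4-(propan-2-yl)cyclohexan-1-ol | CC(C)[C@@H]1CC[C@](O)(CO)[C@H](COCc2ccccc2)[C@H]1C=C | intermediate
32 | (5R,6S,7S,8S)-6-[(benzyloxy)methyl]-7-ethenyl-2,2-dimethyl-8-(propan-2-yl)-1,3-dioxaspiro[4.5]decane | CC(C)[C@@H]1CC[C@]2(COC(C)(C)O2)[C@H](COCc3ccccc3)[C@H]1C=C | intermediate
33 | [(5R,6S,7S,8S)-7-ethenyl-2,2-dimethyl-8-(propan-2-yl)-1,3-dioxaspiro[4.5]decan-6-yl]methanol | CC(C)[C@@H]1CC[C@]2(COC(C)(C)O2)[C@H](CO)[C@H]1C=C | intermediate
34 | (5R,6R,7S,8S)-7-ethenyl-2,2-dimethyl-8-(propan-2-yl)-1,3-dioxaspiro[4.5]decane-6-carbaldehyde | CC(C)[C@@H]1CC[C@]2(COC(C)(C)O2)[C@H](C=O)[C@H]1C=C | intermediate (not isolated)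
35 | (5R,6R,7S,8S)-7-ethenyl-2,2-dimethyl-8-(propan-2-yl)-1,3-dioxaspiro[4.5]decane-6-carboxylic acid | CC(C)[C@@H]1CC[C@]2(COC(C)(C)O2)[C@H](C(=O)O)[C@H]1C=C | intermediate
36 | secondary ozonide (1,2,4-trioxolan-3-yl in place of the vinyl group of 35) | CC(C)[C@@H]1CC[C@]2(COC(C)(C)O2)[C@H](C(=O)O)[C@H]1C3OCOO3 | intermediate (not isolated)
37 | (5R,6R,7S,8S)-7-formyl-2,2-dimethyl-8-(propan-2-yl)-1,3-dioxaspiro[4.5]decane-6-carboxylic acid | CC(C)[C@@H]1CC[C@]2(COC(C)(C)O2)[C@H](C(=O)O)[C@H]1C=O | intermediate
38 | cesium carboxylate of 37 | CC(C)[C@@H]1CC[C@]2(COC(C)(C)O2)[C@H](C(=O)[O-])[C@H]1C=O.[Cs+] | intermediate (not isolated)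
39 | cesium C8 carbanion: ester of 37 with the 2-(allyloxycarbonyl)-2-(diethoxyphosphoryl)ethyl unit | CC(C)[C@@H]1CC[C@]2(COC(C)(C)O2)[C@H](C(=O)OC[C-](C(=O)OCC=C)P(=O)(OCC)OCC)[C@H]1C=O.[Cs+] | intermediate (not isolated)
40 | allyl (5aR,6S,9R,9aR)-9-hydroxy-9-(hydroxymethyl)-1-oxo-6-(propan-2-yl)-1,3,5a,6,7,8,9,9a-octahydro-2-benzoxepine-4-carboxylate, as the isopropylidene acetal | CC(C)[C@@H]1CC[C@]3(COC(C)(C)O3)[C@@H]2C(=O)OCC(C(=O)OCC=C)=C[C@@H]12 | intermediate
41 | allyl (5aR,6S,9R,9aR)-9-hydroxy-9-(hydroxymethyl)-1-oxo-6-(propan-2-yl)-1,3,5a,6,7,8,9,9a-octahydro-2-benzoxepine-4-carboxylate | CC(C)[C@@H]1CC[C@](O)(CO)[C@@H]2C(=O)OCC(C(=O)OCC=C)=C[C@@H]12 | intermediate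
42 | mixed anhydride of 23 with 2,4,6-trichlorobenzoic acid | CC(C)[C@H]1CC[C@@]3(COC(C)(C)O3)[C@H]2C(=O)OCC(C(=O)OC(=O)c4c(Cl)cc(Cl)cc4Cl)=C[C@H]12 | intermediate (not isolated)
43 | ester of acid 23 with the primary (C13′) hydroxyl of 41: half A as acetonide, half B as allyl ester | CC(C)[C@H]1CC[C@@]5(COC(C)(C)O5)[C@H]2C(=O)OCC(C(=O)OC[C@@]3(O)CC[C@@H](C(C)C)[C@@H]4C=C(C(=O)OCC=C)COC(=O)[C@H]43)=C[C@H]12 | intermediate
44 | as 43 with the half B allyl ester cleaved to the free C12′ carboxylic acid | CC(C)[C@H]1CC[C@@]5(COC(C)(C)O5)[C@H]2C(=O)OCC(C(=O)OC[C@@]3(O)CC[C@@H](C(C)C)[C@@H]4C=C(C(=O)O)COC(=O)[C@H]43)=C[C@H]12 | intermediate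
45 | CNP0340505.1: (5aR,6S,9R,9aR)-9-hydroxy-9-({[(5aS,6R,9S,9aS)-9-hydroxy-9-(hydroxymethyl)-1-oxo-6-(propan-2-yl)-1,3,5a,6,7,8,9,9a-octahydro-2-benzoxepine-4-carbonyl]oxy}methyl)-1-oxo-6-(propan-2-yl)-1,3,5a,6,7,8,9,9a-octahydro-2-benzoxepine-4-carboxylic acid | CC(C)[C@H]1CC[C@@](O)(CO)[C@H]2C(=O)OCC(C(=O)OC[C@@]3(O)CC[C@@H](C(C)C)[C@@H]4C=C(C(=O)O)COC(=O)[C@H]43)=C[C@H]12 | target

## Step count and risks

Total step count: 28 (1 reagent step, 12 steps in each enantiomeric series, 3 steps after the union).
Longest linear sequence: 15 steps (steps 2–13, then 26–28; the S series, steps 14–25 then 26–28, is equally long).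

Three steps most likely to fail:

1. Step 12 (carries the label). Retro-Michael expulsion of the carboxylate from the C8 carbanion may outpace the seven-membered ring-closing olefination, because the ester must first adopt its disfavoured s-cis geometry; the acrylate would then be consumed by oligomerisation or by C-alkylation of the aldehyde enolate at C6. The fallback uses known chemistry only, sets out from 19 and comes back at 22. Base-catalysed oxa-Michael addition of 4-methoxybenzyl alcohol to 3 gives allyl 2-(diethoxyphosphoryl)-3-[(4-methoxybenzyl)oxy]propanoate F1. Intermolecular Horner–Wadsworth–Emmons reaction of the sodium salt of 19 with the anion of F1 (NaH, THF) should give the (E)-enoate acid with the 4-methoxybenzyloxymethyl group on C8 F2, in which C6 and C9 are cis about C7=C8 as usual for α-substituted phosphonoacetates. DDQ (CH2Cl2/pH 7 buffer) removes the 4-methoxybenzyl ether to give the C9 hydroxy acid F3. Mitsunobu lactonisation (PPh3, DIAD, toluene, high dilution) then joins O10 to C9 by SN2 displacement at the primary allylic carbon and returns 22.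

2. Step 24 (carries the label). The same competition between retro-Michael loss and ring-closing olefination applies on the antipode. The fallback sets out from 37 and comes back at 40 by the same known operations: Horner–Wadsworth–Emmons reaction of the sodium salt of 37 with the anion of reagent F1 gives the antipodal (E)-enoate acid F4, DDQ gives the antipodal C9′ hydroxy acid F5, and Mitsunobu lactonisation closes O10′–C9′ to give 40.

3. Step 26. Under the basic acyl-activation conditions the activated enoic acid may deconjugate through a vinylketene with loss of the C6 configuration, and the primary hydroxyl of the diol may transfer intramolecularly onto its own lactone carbonyl faster than it is acylated intermolecularly. The fallback replaces acyl activation by O-alkylation, sets out from 41 and comes back at 43. Selective sulfonylation of the primary hydroxyl (TsCl, Et3N, dibutyltin oxide Bu2SnO cat., CH2Cl2) gives the primary tosylate of the half B diol F6. DBU closes the half B spiro-epoxide allyl ester F7 by attack of the tertiary alkoxide, leaving the C4′ configuration untouched. The cesium salt of 23 (Cs2CO3, DMF, 50 °C) then opens F7 at its CH2 carbon, which forms the C12–O–C13′ ester and the tertiary hydroxyl of 43 without activating the enoic acid and without ever exposing a free primary hydroxyl next to the lactone.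

## Further compounds

F1 | step 12 | allyl 2-(diethoxyphosphoryl)-3-[(4-methoxybenzyl)oxy]propanoate | COc1ccc(COCC(C(=O)OCC=C)P(=O)(OCC)OCC)cc1
F2 | step 12 | (E)-enoate acid of the R series: 19 with the formyl group replaced by CH=C(CO2allyl)CH2O(4-methoxybenzyl), C6 and C9 cis | CC(C)[C@H]1CC[C@@]2(COC(C)(C)O2)[C@@H](C(=O)O)[C@@H]1/C=C(\COCc3ccc(OC)cc3)C(=O)OCC=C
F3 | step 12 | C9 hydroxy acid of the R series: F2 without the 4-methoxybenzyl group | CC(C)[C@H]1CC[C@@]2(COC(C)(C)O2)[C@@H](C(=O)O)[C@@H]1/C=C(\CO)C(=O)OCC=C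
F4 | step 24 | (E)-enoate acid of the S series, antipode of F2 | CC(C)[C@@H]1CC[C@]2(COC(C)(C)O2)[C@H](C(=O)O)[C@H]1/C=C(\COCc3ccc(OC)cc3)C(=O)OCC=C
F5 | step 24 | C9′ hydroxy acid of the S series, antipode of F3 | CC(C)[C@@H]1CC[C@]2(COC(C)(C)O2)[C@H](C(=O)O)[C@H]1/C=C(\CO)C(=O)OCC=C
F6 | step 26 | primary (C13′) p-toluenesulfonate of diol 41 | CC(C)[C@@H]1CC[C@](O)(COS(=O)(=O)c3ccc(C)cc3)[C@@H]2C(=O)OCC(C(=O)OCC=C)=C[C@@H]12
F7 | step 26 | half B spiro-epoxide allyl ester (oxirane spanning C4′ and C13′) | CC(C)[C@@H]1CC[C@]3(CO3)[C@@H]2C(=O)OCC(C(=O)OCC=C)=C[C@@H]12
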